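**Retrosynthetic overview**
1. Target 27 ⇐ acetylation of allylic alcohol 26 ⇐ late Ni/Cr-mediated (Nozaki–Hiyama–Kishi) union of vinyl iodide 14 (C13, fragment A) with aldehyde 24 (C12, fragment B); this makes the C7–C8 bond and the C7 carbinol.
2. Fragment A: 14 ⇐ geminal vinylsilane 13 ⇐ oxidative 1,3-transposition of the MeLi adduct of enone 11 ⇐ ketone 10. Its quaternary/tertiary pair comes from Cu-catalysed asymmetric methyl addition to 2-alkylcyclohexenone 6 followed by anti C-methylation; 6 ⇐ Negishi coupling of 2-iodocyclohexenone with the zinc reagent from hydrosilylated 4-bromobut-1-yne.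
3. Fragment B: 24 ⇐ Claisen rearrangement (E-trisubstituted alkene) of the vinyl ether of isopropenyl carbinol 22 ⇐ aldehyde 19 ⇐ B-alkyl Suzuki coupling of 4-bromofuran-2(5H)-one with hydroborated acrolein dimethyl acetal.
4. Rings: none is built. The carbocycle comes from cyclohex-2-en-1-one (decorated first) and the butenolide from 4-bromofuran-2(5H)-one (carried through fragment B).

Assumption: in the ligand-controlled step 15 the ligand enantiomer named is taken to give the configuration shown; if the sense of induction is the reverse, its mirror image is used. In step 4 the ligand is used as the enantiomer that delivers the configuration shown.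

**Step 1**
Reactants: 1 cyclohex-2-en-1-one
Product: 2 2-iodocyclohex-2-en-1-one
Conditions: I2 (1.5 equiv), K2CO3 (1.2 equiv), DMAP (0.2 equiv), THF/H2O 1:1, rt
Reagents that add atoms: iodine, II
Why: Amine-catalysed α-iodination of an enone (Baylis–Hillman-type addition of DMAP, iodination of the enolate, elimination) gives the α-iodoenone.

**Step 2**
Reactants: 3 4-bromobut-1-yne
Product: 4 (4-bromobut-1-en-2-yl)triethylsilane
Conditions: Et3SiH (1.2 equiv), [Cp*Ru(MeCN)3]PF6 (1 mol %), CH2Cl2, 0 °C to rt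
Reagents that add atoms: triethylsilane, CC[SiH](CC)CC
Why: Cationic ruthenium-catalysed alkyne hydrosilylation is Markovnikov-selective on terminal alkynes and gives the geminal (2-silyl) alkene, with the primary bromide untouched.

**Step 3**
Reactants: 4 (4-bromobut-1-en-2-yl)triethylsilane; 2 2-iodocyclohex-2-en-1-one
Product: 6 2-[3-(triethylsilyl)but-3-en-1-yl]cyclohex-2-en-1-one, via alkylzinc bromide 5 (not isolated)
Conditions: Zn dust (activated with BrCH2CH2Br/TMSCl), LiCl, THF, 50 °C; then 2, Pd2(dba)3 (2.5 mol %), tri(2-furyl)phosphine (10 mol %), THF/DMF, rt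
Reagents that add atoms: none
Why: LiCl-promoted zinc insertion into the primary bromide and Negishi coupling with the α-iodoenone form the sp3–sp2 bond; alkylzinc halides do not add to the ketone.

**Step 4**
Reactants: 6 2-[3-(triethylsilyl)but-3-en-1-yl]cyclohex-2-en-1-one
Product: 8 trimethyl({(3R)-3-methyl-2-[3-(triethylsilyl)but-3-en-1-yl]cyclohex-1-en-1-yl}oxy)silane, via aluminium enolate 7 (not isolated)
Conditions: Me3Al (1.5 equiv), CuTC (copper thiophene-2-carboxylate, C5H3CuO2S, 5 mol %), BINOL bis(1-phenylethyl)amine phosphoramidite (10 mol %; all-like diastereomer, the enantiomer that gives 3R being chosen by trial), Et2O, −30 °C; then TMSOTf (2 equiv), THF, −30 to 0 °C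
Reagents that add atoms: trimethylaluminium, C[Al](C)C; trimethylsilyl trifluoromethanesulfonate, C[Si](C)(C)OS(=O)(=O)C(F)(F)F
Why: Copper-catalysed asymmetric conjugate addition to the α-substituted enone sets the methyl-bearing centre (3R) by ligand control, and O-silylation of the aluminium enolate fixes the enolate regiochemistry.

**Step 5**
Reactants: 8 trimethyl({(3R)-3-methyl-2-[3-(triethylsilyl)but-3-en-1-yl]cyclohex-1-en-1-yl}oxy)silane
Product: 10 (2R,3R)-2,3-dimethyl-2-[3-(triethylsilyl)but-3-en-1-yl]cyclohexan-1-one, via lithium enolate 9 (not isolated)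
Conditions: MeLi (1.05 equiv), THF, 0 °C; then HMPA (3 equiv), MeI (5 equiv), −78 to −20 °C
Reagents that add atoms: iodomethane, CI
Why: Regiospecific enolate generation from the silyl enol ether and C-methylation; the neighbouring methyl sits pseudoaxial to avoid allylic strain, so MeI enters anti to it and the quaternary centre forms with the two methyls trans (2R).

**Step 6**
Reactants: 10 (2R,3R)-2,3-dimethyl-2-[3-(triethylsilyl)but-3-en-1-yl]cyclohexan-1-one
Product: 11 (5R,6R)-5,6-dimethyl-6-[3-(triethylsilyl)but-3-en-1-yl]cyclohex-2-en-1-one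
Conditions: IBX (2.5 equiv), toluene/DMSO 2:1, 75 °C
Reagents that add atoms: none
Why: IBX dehydrogenation of a ketone to the enone; only the CH2 side can enolise because the other α-carbon is quaternary.

**Step 7**
Reactants: 11 (5R,6R)-5,6-dimethyl-6-[3-(triethylsilyl)but-3-en-1-yl]cyclohex-2-en-1-one
Product: 12 (5R,6R)-1,5,6-trimethyl-6-[3-(triethylsilyl)but-3-en-1-yl]cyclohex-2-en-1-ol (both C1 epimers)
Conditions: MeLi (1.5 equiv), Et2O, −78 to 0 °C; H2O quench
Reagents that add atoms: methyllithium, [Li]C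
Why: Methyllithium adds 1,2 to the enone to give the tertiary allylic alcohol; the new carbinol centre is destroyed in the next step, so its configuration is irrelevant.

**Step 8**
Reactants: 12 (5R,6R)-1,5,6-trimethyl-6-[3-(triethylsilyl)but-3-en-1-yl]cyclohex-2-en-1-ol
Product: 13 (4R,5R)-3,4,5-trimethyl-4-[3-(triethylsilyl)but-3-en-1-yl]cyclohex-2-en-1-one
Conditions: pyridinium chlorochromate (C5H5NH)[CrO3Cl] (2.5 equiv), 4 Å molecular sieves, CH2Cl2, rt
Reagents that add atoms: pyridinium chlorochromate, [O-][Cr](=O)(=O)Cl.c1cc[nH+]cc1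
Why: Dauben–Babler oxidative transposition: the tertiary allylic chromate ester undergoes a [3,3] shift and the resulting secondary chromate is oxidised to the β-methyl enone, without touching either stereocentre.

**Step 9**
Reactants: 13 (4R,5R)-3,4,5-trimethyl-4-[3-(triethylsilyl)but-3-en-1-yl]cyclohex-2-en-1-one
Product: 14 (4R,5R)-4-(3-iodobut-3-en-1-yl)-3,4,5-trimethylcyclohex-2-en-1-one
Conditions: NIS (1.3 equiv), 2,6-lutidine (0.3 equiv), (CF3)2CHOH, 0 °C
Reagents that add atoms: N-iodosuccinimide, O=C1CCC(=O)N1I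
Why: Iododesilylation (ipso substitution through a β-silyl-stabilised cation) turns the electron-rich vinylsilane into the 2-iodoalkene; the electron-poor enone alkene does not react.

**Step 10**
Reactants: 15 3,3-dimethoxyprop-1-ene; 16 4-bromofuran-2(5H)-one
Product: 18 4-(3,3-dimethoxypropyl)furan-2(5H)-one, via alkyl-9-BBN 17 (not isolated)
Conditions: 9-BBN (1.1 equiv), THF, 0 °C to rt; then 16, Pd(dppf)Cl2 (5 mol %), K3PO4·H2O (3 equiv), DMF/THF, rt
Reagents that add atoms: none
Why: Anti-Markovnikov hydroboration followed by B-alkyl Suzuki–Miyaura coupling with the β-bromo butenolide (a vinylogous acyl bromide, which undergoes fast oxidative addition) installs the C3 acetal chain.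

**Step 11**
Reactants: 18 4-(3,3-dimethoxypropyl)furan-2(5H)-one
Product: 19 3-(5-oxo-2,5-dihydrofuran-3-yl)propanal
Conditions: 1 M aq. HCl/THF 1:4, rt
Reagents that add atoms: water, O
Why: Acid-catalysed acetal hydrolysis frees the aldehyde; the butenolide is stable to dilute acid.

**Step 12**
Reactants: 19 3-(5-oxo-2,5-dihydrofuran-3-yl)propanal; 20 2-bromopropene
Product: 22 4-(3-hydroxy-4-methylpent-4-en-1-yl)furan-2(5H)-one (racemic), via isopropenylchromium dichloride 21 (not isolated)
Conditions: 20 (3 equiv), CrCl2 (4 equiv), NiCl2 (1 mol %), DMF, rt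
Reagents that add atoms: none
Why: Nozaki–Hiyama–Kishi addition is aldehyde-selective, so the lactone survives; the carbinol centre is racemic and is consumed in the rearrangement of step 14.

**Step 13**
Reactants: 22 4-(3-hydroxy-4-methylpent-4-en-1-yl)furan-2(5H)-one
Product: 23 4-[3-(ethenyloxy)-4-methylpent-4-en-1-yl]furan-2(5H)-one (racemic)
Conditions: ethyl vinyl ether (solvent), Hg(OAc)2 (0.3 equiv), reflux; K2CO3 quench
Reagents that add atoms: ethyl vinyl ether, C=COCC
Why: Hg(OAc)2-catalysed transvinylation (vinyl ether exchange) converts the secondary allylic alcohol into its allyl vinyl ether under neutral conditions.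

**Step 14**
Reactants: 23 4-[3-(ethenyloxy)-4-methylpent-4-en-1-yl]furan-2(5H)-one
Product: 24 (E)-4-methyl-7-(5-oxo-2,5-dihydrofuran-3-yl)hept-4-enal
Conditions: toluene, sealed tube, 130 °C
Reagents that add atoms: none
Why: Claisen rearrangement through a chair transition state with the carbinol substituent equatorial (an axial position would clash with the 2-methyl group) gives the γ,δ-unsaturated aldehyde with the E-trisubstituted alkene.

**Step 15**
Reactants: 14 (4R,5R)-4-(3-iodobut-3-en-1-yl)-3,4,5-trimethylcyclohex-2-en-1-one; 24 (E)-4-methyl-7-(5-oxo-2,5-dihydrofuran-3-yl)hept-4-enal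
Product: 26 4-[(3E,7R)-7-hydroxy-4-methyl-8-methylidene-10-[(1R,6R)-1,2,6-trimethyl-4-oxocyclohex-2-en-1-yl]dec-3-en-1-yl]furan-2(5H)-one, via alkenylchromium species 25 (not isolated)
Conditions: CrCl2 (3 equiv), N-{2-[(4S)-4-isopropyl-4,5-dihydro-1,3-oxazol-2-yl]-6-methylphenyl}methanesulfonamide (3.3 equiv), Et3N (3.3 equiv), THF, rt, 1 h; then NiCl2 (2 mol %), 14 (1.2 equiv), 24, THF, rt; aqueous ethylenediamine work-up (ligand recovered)
Reagents that add atoms: none
Why: Asymmetric Nozaki–Hiyama–Kishi coupling: zerovalent nickel inserts into the C–I bond, transmetalation gives an alkenylchromium that adds only to the aldehyde (enone and butenolide untouched), and the chiral sulfonamide on chromium selects the aldehyde face that gives 7R.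

**Step 16**
Reactants: 26 4-[(3E,7R)-7-hydroxy-4-methyl-8-methylidene-10-[(1R,6R)-1,2,6-trimethyl-4-oxocyclohex-2-en-1-yl]dec-3-en-1-yl]furan-2(5H)-one
Product: 27 4-[(3E,7R)-7-acetoxy-4-methyl-8-methylidene-10-[(1R,6R)-1,2,6-trimethyl-4-oxocyclohex-2-en-1-yl]dec-3-en-1-yl]furan-2(5H)-one (CNP0204194.1)
Conditions: Ac2O (3 equiv), pyridine (5 equiv), DMAP (0.1 equiv), CH2Cl2, 0 °C to rt
Reagents that add atoms: acetic anhydride, CC(=O)OC(C)=O
Why: DMAP-catalysed acylation of the secondary allylic alcohol proceeds with retention at C7 and leaves all other groups alone.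

**Compound list**
1 | cyclohex-2-en-1-one | O=C1C=CCCC1 | starting material
2 | 2-iodocyclohex-2-en-1-one | O=C1CCCC=C1I | intermediate
3 | 4-bromobut-1-yne | C#CCCBr | starting material
4 | (4-bromobut-1-en-2-yl)triethylsilane | C=C(CCBr)[Si](CC)(CC)CC | intermediate
5 | [3-(triethylsilyl)but-3-en-1-yl]zinc bromide | C=C(CC[Zn]Br)[Si](CC)(CC)CC | intermediate (not isolated)
6 | 2-[3-(triethylsilyl)but-3-en-1-yl]cyclohex-2-en-1-one | C=C(CCC1=CCCCC1=O)[Si](CC)(CC)CC | intermediate
7 | dimethylaluminium (3R)-3-methyl-2-[3-(triethylsilyl)but-3-en-1-yl]cyclohex-1-en-1-olate | C=C(CCC1=C(O[Al](C)C)CCC[C@H]1C)[Si](CC)(CC)CC | intermediate (not isolated)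
8 | trimethyl({(3R)-3-methyl-2-[3-(triethylsilyl)but-3-en-1-yl]cyclohex-1-en-1-yl}oxy)silane | C=C(CCC1=C(O[Si](C)(C)C)CCC[C@H]1C)[Si](CC)(CC)CC | intermediate
9 | lithium (3R)-3-methyl-2-[3-(triethylsilyl)but-3-en-1-yl]cyclohex-1-en-1-olate | C=C(CCC1=C(O[Li])CCC[C@H]1C)[Si](CC)(CC)CC | intermediate (not isolated)
10 | (2R,3R)-2,3-dimethyl-2-[3-(triethylsilyl)but-3-en-1-yl]cyclohexan-1-one | C=C(CC[C@@]1(C)C(=O)CCC[C@H]1C)[Si](CC)(CC)CC | intermediate
11 | (5R,6R)-5,6-dimethyl-6-[3-(triethylsilyl)but-3-en-1-yl]cyclohex-2-en-1-one | C=C(CC[C@@]1(C)C(=O)C=CC[C@H]1C)[Si](CC)(CC)CC | intermediate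
12 | (5R,6R)-1,5,6-trimethyl-6-[3-(triethylsilyl)but-3-en-1-yl]cyclohex-2-en-1-ol (C1 epimers) | C=C(CC[C@@]1(C)C(C)(O)C=CC[C@H]1C)[Si](CC)(CC)CC | intermediate
13 | (4R,5R)-3,4,5-trimethyl-4-[3-(triethylsilyl)but-3-en-1-yl]cyclohex-2-en-1-one | C=C(CC[C@@]1(C)C(C)=CC(=O)C[C@H]1C)[Si](CC)(CC)CC | intermediate
14 | (4R,5R)-4-(3-iodobut-3-en-1-yl)-3,4,5-trimethylcyclohex-2-en-1-one | C=C(I)CC[C@@]1(C)C(C)=CC(=O)C[C@H]1C | intermediate
15 | 3,3-dimethoxyprop-1-ene | C=CC(OC)OC | starting material
16 | 4-bromofuran-2(5H)-one | O=C1C=C(Br)CO1 | starting material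
17 | 9-(3,3-dimethoxypropyl)-9-borabicyclo[3.3.1]nonane | COC(OC)CCB1C2CCCC1CCC2 | intermediate (not isolated)
18 | 4-(3,3-dimethoxypropyl)furan-2(5H)-one | COC(OC)CCC1=CC(=O)OC1 | intermediate
19 | 3-(5-oxo-2,5-dihydrofuran-3-yl)propanal | O=CCCC1=CC(=O)OC1 | intermediate
20 | 2-bromopropene | C=C(C)Br | starting material
21 | dichloro(prop-1-en-2-yl)chromium | C=C(C)[Cr](Cl)Cl | intermediate (not isolated)
22 | 4-(3-hydroxy-4-methylpent-4-en-1-yl)furan-2(5H)-one (racemic) | C=C(C)C(O)CCC1=CC(=O)OC1 | intermediate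
23 | 4-[3-(ethenyloxy)-4-methylpent-4-en-1-yl]furan-2(5H)-one (racemic) | C=COC(CCC1=CC(=O)OC1)C(C)=C | intermediate
24 | (E)-4-methyl-7-(5-oxo-2,5-dihydrofuran-3-yl)hept-4-enal | O=CCC/C(C)=C/CCC1=CC(=O)OC1 | intermediate
25 | dichloro{4-[(1R,6R)-1,2,6-trimethyl-4-oxocyclohex-2-en-1-yl]but-1-en-2-yl}chromium (sulfonamide ligand on chromium not drawn) | C=C([Cr](Cl)Cl)CC[C@@]1(C)C(C)=CC(=O)C[C@H]1C | intermediate (not isolated)
26 | 4-[(3E,7R)-7-hydroxy-4-methyl-8-methylidene-10-[(1R,6R)-1,2,6-trimethyl-4-oxocyclohex-2-en-1-yl]dec-3-en-1-yl]furan-2(5H)-one | C=C(CC[C@@]1(C)C(C)=CC(=O)C[C@H]1C)[C@@H](CC/C(C)=C/CCC1=CC(=O)OC1)O | intermediate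
27 | 4-[(3E,7R)-7-acetoxy-4-methyl-8-methylidene-10-[(1R,6R)-1,2,6-trimethyl-4-oxocyclohex-2-en-1-yl]dec-3-en-1-yl]furan-2(5H)-one (CNP0204194.1) | C=C(CC[C@@]1(C)C(C)=CC(=O)C[C@H]1C)[C@@H](CC/C(C)=C/CCC1=CC(=O)OC1)OC(C)=O | target

**Totals**
Total step count: 16.
Longest linear sequence: 10 steps (step 2 or step 1, then 3, 4, 5, 6, 7, 8, 9, 15, 16). The fragment B arm is 7 steps (10 to 16).

**Steps most likely to fail**

Step 4 (asymmetric methyl addition to a 2-alkylated enone; risk of low conversion or low ee). The fallback sets the methyl centre on the unsubstituted enone and brings the side chain in afterwards. It sets out from 1 and 4. From 1, Cu(OTf)2 (2 mol %) with the BINOL bis(1-phenylethyl)amine phosphoramidite (all-like diastereomer, as the enantiomer found in a two-run screen to furnish 3R), Me2Zn, toluene, −30 °C, then TMSOTf, gives trimethyl{[(3R)-3-methylcyclohex-1-en-1-yl]oxy}silane F1. Bromide 4 is converted with NaI in acetone into (4-iodobut-1-en-2-yl)triethylsilane F2. F1 is treated with MeLi (THF, 0 °C) and then with F2 and HMPA to give (2S,3R)-3-methyl-2-[3-(triethylsilyl)but-3-en-1-yl]cyclohexan-1-one F3; alkylation occurs anti to the methyl group, and this centre is erased in the next operation. Equilibrating silylation (TMSCl, NaI, Et3N, MeCN, rt) then gives the more substituted enol ether, which is 8, and the route continues with step 5.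

Step 9 (ipso-iododesilylation of a geminal vinylsilane; risk of attack at the terminal carbon or a sluggish reaction). The fallback is halogen addition followed by elimination, which gives the vinyl bromide. It sets out from 13. Br2 (1.0 equiv), CH2Cl2, −78 °C gives (4R,5R)-4-[3,4-dibromo-3-(triethylsilyl)butyl]-3,4,5-trimethylcyclohex-2-en-1-one F4; both carbons now carry bromine, so the regiochemistry of halonium opening no longer matters. Bu4NF in THF at 0 °C removes silicon together with the terminal bromide (anti elimination) to give (4R,5R)-4-(3-bromobut-3-en-1-yl)-3,4,5-trimethylcyclohex-2-en-1-one F5. F5 is a 2-bromoalkene of the same kind as 20; it takes the place of 14 in step 15 (NiCl2 raised to 5 mol %) and the route is rejoined at 26.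

Step 15 (ligand control of the C7 configuration; risk of a low diastereomer ratio, and the C7 epimers are unlikely to be separable).

**Further compounds**
F1 | step 4 | trimethyl{[(3R)-3-methylcyclohex-1-en-1-yl]oxy}silane | C1=C(O[Si](C)(C)C)CCC[C@H]1C
F2 | step 4 | (4-iodobut-1-en-2-yl)triethylsilane | C=C(CCI)[Si](CC)(CC)CC
F3 | step 4 | (2S,3R)-3-methyl-2-[3-(triethylsilyl)but-3-en-1-yl]cyclohexan-1-one | C=C(CC[C@@H]1C(=O)CCC[C@H]1C)[Si](CC)(CC)CC
F4 | step 9 | (4R,5R)-4-[3,4-dibromo-3-(triethylsilyl)butyl]-3,4,5-trimethylcyclohex-2-en-1-one | BrCC(Br)(CC[C@@]1(C)C(C)=CC(=O)C[C@H]1C)[Si](CC)(CC)CC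
F5 | step 9 | (4R,5R)-4-(3-bromobut-3-en-1-yl)-3,4,5-trimethylcyclohex-2-en-1-one | C=C(Br)CC[C@@]1(C)C(C)=CC(=O)C[C@H]1C
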